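A level stretch of monomer in chains is easily read as a stalled reaction, yet in the north-east run free monomer stands beside it at 0%.

| setting | north-east | west | flask |
|---|---|---|---|
| free monomer | 0.40 M | 0.40 M | 0.40 M |
| protic impurity | 0.17 M | 0.26 M | 0.120 M |
| initiator | 0.5 mol% | 0.5 mol% | 0.5 mol% |
| remark | run made earlier | run made earlier |  |
| time |  |  | 4.0 d |

- north-east (time / d: monomer in chains / %, free monomer / %): 0.250: 43, 20; 0.833: 55, 0; 1.25: 56, 0; 2.08: 57, 1; 3.00: 56, 0; 4.00: 55, 3; 5.00: 55, 4
- west (time / d: monomer in chains / %, free monomer / %): 0.417: 31, 2; 0.625: 35, 2; 0.833: 33, 2; 1.25: 31, 2; 2.08: 34, 0; 3.00: 34, 2; 5.00: 33, 1

(standard deviation of a reading: 2 percentage points)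

- the earlier runs were read with a standard deviation of 2 percentage points
- candidate steps: free monomer + initiator -> living end + monomer in chains; free monomer + living end -> monomer in chains + living end; protic impurity + free monomer -> quenched substrate; living end + monomer in chains -> dead end
- the reaction counts as stopped when no species that holds the free monomer changes by six tenths of a point or more over the second half of the time

- at 4.0 d, what has stopped the reaction, if anything has (forward and back rates have come level / no working catalyst is left / all of the free monomer has reacted / it is still moving)
- amount of monomer in chains at 4.0 d, in percent of the free monomer charged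

For the flask, 70.0% is the chain share: the fraction of the charge left once protic impurity has taken free monomer one for one, that is one minus c(protic impurity)/c(free monomer). The same sum gives 57.5% for north-east, against a reading of 56%, and 35.0% for west, against 34%, both within the scatter of 2 percentage points.

Whether the flask gets there is a question of rate, reckoned on the fraction left. North-east keeps 20% after 0.250 d, which reads as:

loss rate = ln(1/fraction left)/time = 6.44 d⁻¹

Taking this rate over for the flask, the chains' part of that loss gives a slowing factor of 1.86 once quenching ends:

rate after quenching = 3.46 d⁻¹

Reaching 2.00% left by 4.0 d needs:

needed rate = 0.978 d⁻¹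

The rate after quenching is higher than that by a factor of 3.54, and this estimate leaves that much room for average slowing from living ends turning into dead ends. The reckoning here therefore expects under 2.00% of the free monomer left by 4.0 d, counted as all of it reacted, and 70.0% in chains. The forecast says all of the free monomer has reacted and 68%, less in chains than this reckoning's 70.0%, holding that “Quenching is fast relative to propagation”.

At 4.0 d the flask's outcome is: all of the free monomer has reacted.

    free monomer + initiator → living end + monomer in chains (k = 0.0210 M⁻¹ min⁻¹)
    free monomer + living end → monomer in chains + living end, rate k2*[living end]*[free monomer] (k = 3.90 M⁻¹ min⁻¹)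
    protic impurity + free monomer → quenched substrate (k = 0.240 M⁻¹ min⁻¹)
    living end + monomer in chains → dead end (k = 0.00560 M⁻¹ min⁻¹)

The flask holds 69.2% in chains against the chain share of 70.0%, with 0.37% of its free monomer left. With 0.48 M of protic impurity, the neighbouring flask has a chain share of −20.0%, below zero, so free monomer is the limiting reagent and the one-for-one sum leaves 16.7% of the impurity. That flask ends with 0% of its free monomer, 18% of its protic impurity and 1.08% in chains.

The data were generated by integration for an exercise, and the scatter is random.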